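## Structural features

The target is a 2-amino-2-imidazoline (a cyclic guanidine, ring atoms N1, C2, N3, C4, C5) bonded through C4 to C3 of a 2,5-dibromo-1H-indole. C4 is the only stereocentre and is (R); it lies between the unsubstituted methylene C5 and the indole C3, so no neighbouring stereocentre can relay or correct its configuration. The C4–N3 bond is the fragile element: an indol-3-ylmethyl nitrogen can ionise with help from the indole nitrogen lone pair (azafulvene formation, as in gramine chemistry), most readily when N3 carries an acceptor group while the indole nitrogen is free, and this would racemise C4. The 2-bromoindole is sensitive to acid (C3 protonation and hydrolysis towards the oxindole) and, whenever C3 carries a C=O or C=N group, to nucleophilic displacement at C2; the two aryl bromides also rule out hydrogenolysis, dissolving metals, stannane radical chemistry and most zerovalent palladium or nickel chemistry. The free guanidine is strongly basic and very polar, so it is best uncovered in the last step. The real difficulty is therefore to create one isolated benzylic C–N stereocentre beside an electron-rich, halogenated heteroarene and then to keep it. The key step uses the fact that N3–C4 can be drawn from an aldimine C=N and C5–N1–C2 from the C–N=C unit of an α-isothiocyanato carbonyl compound, so that one addition–cyclisation forms C4–C5 and N3–C2, sets C4, and leaves a sulfur at C2 that is later exchanged for the exocyclic NH2.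

## Logic of the disconnections

**22 ⇒ 20.** The exocyclic C2–N bond of 22 is cut and C2 receives a thiocarbonyl sulfur. Sulfur is the atom that the ring-forming step delivers at C2, and 20 is neutral and easy to purify whereas 22 is a strong base. The gain is that no guanidine has to be carried or protected. The forward step must alkylate sulfur only (through 21) and then replace it by nitrogen without ionising the C4–N3 bond.

**20 ⇒ 18.** The N3–S(sulfonyl) bond and the indole N–C(carbamate) bond are cut. Both groups are needed earlier, because they make the imine carbon electrophilic and shut off azafulvene formation. The gain is that both can be released in one flask. The demand is one of order: the sulfonyl group must leave first (giving 19), so that N3 is no longer a leaving group when the indole nitrogen is freed, and the thiolate must attack the nitroarene and not C2–Br.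

**18 ⇒ 16 ⇒ 15.** A C5–C(carboxyl) bond is added back and the acid is returned to its imide. C5 can only be made nucleophilic if it carries an acyl group; that group has no counterpart in 22 and must be excised. The gain is that 15 already holds every ring atom and the stereocentre. The forward steps need an acyl cleavage without oxidant (because of the thiocarbonyl) and without ring-opening at C4, and a hydrodecarboxylation (through 17) that leaves two C–Br bonds, a nitro group and the C=S group untouched.

**15 ⇒ 7 + 13.** The C4–C5 and N3–C2 bonds are cut. This is the most convergent cut of the ring, since it divides the molecule into the complete indole half and a three-atom C–N=C unit, and it is the point where C4 is created. The gain is one ring, two bonds and the stereocentre from two achiral partners. The forward step needs catalyst-controlled addition to one face of the imine and a fast ring closure of 14 that makes the addition irreversible.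

**7 ⇒ 5 + 6; 5 ⇒ 4; 4 ⇒ 1.** The C=N bond, then the indole N–C(carbamate) bond, then the C3–CHO and C2–Br bonds are cut. The last cut returns both indole substituents to a lactam, whose carbonyl becomes the C2 bromide while its enolisable C3 is formylated (through 2 and 3). The gain is a single operation from a commercial lactam to the fully substituted indole aldehyde. The demand is a dehydrating condensation mild enough for the activated C2–Br and the carbamate.

**13 ⇒ 11 ⇒ 10 ⇒ 8 + 9.** The N=C=S group is traced back to an azide (through 12), the C–N3 bond to a C–Cl bond, and the imide N–acyl bond is cut. Each cut is a standard functional-group interchange and ends at two bulk chemicals. The demands are a weakly basic nitrogen nucleophile that spares the imide, and complete removal of inorganic azide before carbon disulfide is used.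

## Other disconnections considered

**Alternative 1:** The cut is the indole C3–C3a bond, so that the benzo-fused pyrrole ring is closed onto a side chain that already holds the complete imidazolidinone with C4 in place.
- Forward key step: the tertiary anilide A1 would be deprotonated by NaOtBu and its amide enolate arylated at the carbon–iodine bond with Pd(OAc)2 and tricyclohexylphosphine (oxidative addition of zerovalent palladium at the iodide ahead of the bromide, enolate binding, reductive elimination). This closes the lactam and gives the oxindole A2. Deoxybromination of the lactam carbonyl would then supply the 2-bromoindole.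
- In its favour: C4 would be brought in from the chiral pool and no asymmetric step is needed, which is a point on which this plan is the better one. The lactam-to-bromide logic for C2–Br is the same as in step 1 of the chosen route and is its equal.
- Against it: the enolate sits β to N3 on an exocyclic carbon, so an E1cB opening of the urea ring and re-closure is geometrically allowed under hot alkoxide and would erode C4. Zerovalent palladium must ignore the aryl bromide throughout. Three 4-methoxybenzyl groups (one on the indole nitrogen, two on urea nitrogens) would need oxidising or hot acidic removal, which a 2-bromoindole tolerates badly. The C2 oxygen of a urea is much harder to exchange for NH2 than the sulfur of 20.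
- Comparison: structurally this plan builds the arene–heterocycle junction and leaves the C4–N bonds alone, while the chosen plan builds the imidazoline on a finished indole. Mechanistically it relies on organopalladium chemistry in the presence of C–Br, the chosen plan on polar organocatalysis that cannot touch C–Br. In step economy it is clearly longer, because A1 needs a multistep assembly and A2 still needs deoxybromination, three deprotections and a urea-to-guanidine exchange.

**Alternative 2:** The cut is C5–N1, made last by amination of an unactivated methyl C–H bond.
- Forward key step: the sulfonylguanidine A3 would be N-iodinated by I2 and PhI(OAc)2, and visible light would cleave the N–I bond. The nitrogen radical would take a hydrogen from the C5 methyl group through a six-membered transition state (a Hofmann–Löffler–Freytag-type relay), and the primary iodide so formed would be displaced by nitrogen to give A4. A3 is (S); the label becomes (R) in A4 only because C5 gains a nitrogen and overtakes the indolyl carbon in priority.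
- In its favour: all three guanidine nitrogens and C2 are in place before the ring closes and nothing has to be excised afterwards. This is better atom economy than the chosen plan, which discards a carboxyl carbon and an oxazolidinone. The step count from 4 would be about equal.
- Against it: the hydrogen to be abstracted is on a primary carbon, while the C4–H bond is benzylic and α to nitrogen and far weaker, so any intermolecular abstraction or over-oxidation at C4 would destroy the only stereocentre. Electrophilic iodine and the trivalent iodine oxidant are not innocent towards an indole, even a tosylated and brominated one. The trichloroethoxysulfonyl and tosyl groups come off under reducing-metal or strongly basic conditions that endanger C–Br.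
- Comparison: structurally both plans close the same ring on a finished indole. Mechanistically this one sets C4 beforehand by an auxiliary or reagent and then runs a radical chain next to it, whereas the chosen plan sets C4 in the ring-forming step by a polar, catalyst-controlled addition and never generates a radical at or next to C4 while an oxidant is present. The alternative is the more elegant on paper and the more exposed at its key step.

**Alternative 3:** The cuts are C5–N1 and C2–N3, made in one operation by a Curtius rearrangement.
- Forward key step: the β-amino acid A5 would react with diphenylphosphoryl azide and a tertiary amine. The acyl azide would lose nitrogen on warming with migration of the CH2 group to nitrogen, and the carbamate N–H would add to the isocyanate to give the imidazolidinone A6. A5 is (S) for the same priority reason as in Alternative 2.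
- In its favour: the rearrangement does not touch C4 and is very dependable, so on reliability of the ring-forming event this plan is the better one. The carboxyl carbon is kept as C2, which is better atom economy than the chosen plan. β-Amino acids of this kind are accessible by established auxiliary-controlled Mannich chemistry, and the acyl azide is no greater hazard than the azide 11 of the chosen route (equal).
- Against it: the ring is delivered with oxygen at C2, so a urea must be activated (strong O-alkylating agent or dehydrative activation) before ammonia can enter, which is harsher and longer than the sulfur exchange from 20. A6 has no bromine at indole C2; late C2 bromination would have to be done next to the sensitive C4–N3 bond, either by lithiation beside an aryl bromide and acidic N–H groups or by electrophilic bromination through a 3-bromoindolenine that invites ionisation at C4. The tosyl group still has to be removed from a 2-bromoindole.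
- Comparison: structurally both plans close the same ring on a finished indole, and the chosen plan has C2–Br and a C2 heteroatom of the right kind from the start. Mechanistically both are polar and stereochemically benign at C4 once it exists; the difference is where C4 comes from. In step economy the alternative is comparable up to A6 and longer from there.

Key step: step 7

Remark on the structures: ring locants of the imidazolidine/imidazoline follow the target throughout (N1, C2, N3, C4 bearing the indolyl group, C5). With these locants the annulation product 15 is (4R,5S), which is the trans isomer, and the (R) label at C4 persists to 22 because C5 always outranks the indolyl carbon. The structures of the precursors, the product and the starting materials were checked against this and no correction is needed.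

Assumption: the catalyst of step 7 is the quinine-derived thiourea 1-[3,5-bis(trifluoromethyl)phenyl]-3-[(8S,9S)-6'-methoxycinchonan-9-yl]thiourea, assumed by analogy with related Mannich additions to deliver the enolate to the Si face of the imine. If the sense proves opposite, the quinidine-derived pseudoenantiomer is used instead.

## Route

Step 1
Reactants: 1 5-bromooxindole
Product: 4 2,5-dibromo-1H-indole-3-carbaldehyde, via aminomethylene oxindole 2 (not isolated), via bromo azafulvene 3 (not isolated)
Conditions: POBr3 (2.5 equiv), DMF (3 equiv), CH2Cl2, 0 °C → reflux; then ice-water, 0 °C → rt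
Reagents that add atoms: N,N-dimethylformamide, CN(C)C=O; phosphorus oxybromide POBr3, O=P(Br)(Br)Br; water, O
Why: Vilsmeier–Haack haloformylation: the bromoiminium reagent formylates the enolisable C3 of the lactam, POBr3 converts the vinylogous urea carbonyl into the C2 bromide with aromatisation, and water hydrolyses the iminium to the aldehyde.

Step 2
Reactants: 4 2,5-dibromo-1H-indole-3-carbaldehyde
Product: 5 tert-butyl 2,5-dibromo-3-formyl-1H-indole-1-carboxylate
Conditions: Boc2O (1.2 equiv), DMAP (5 mol%), MeCN, rt
Reagents that add atoms: di-tert-butyl dicarbonate, CC(C)(C)OC(=O)OC(=O)OC(C)(C)C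
Why: DMAP-catalysed N-acylation of the acidic N–H of a 3-formylindole; the carbamate removes the vinylogous amide donation of the indole nitrogen, so the aldehyde and the later imine react like ordinary electron-poor aryl derivatives.

Step 3
Reactants: 5 tert-butyl 2,5-dibromo-3-formyl-1H-indole-1-carboxylate; 6 2-nitrobenzenesulfonamide
Product: 7 tert-butyl 2,5-dibromo-3-[(E)-{[(2-nitrophenyl)sulfonyl]imino}methyl]-1H-indole-1-carboxylate
Conditions: Ti(OEt)4 (2 equiv), CH2Cl2, 40 °C; brine, filtration through Celite, crystallisation
Reagents that add atoms: none
Why: Lewis acid-mediated dehydrative condensation of an aldehyde with a sulfonamide, in which Ti(OEt)4 activates the carbonyl and consumes the water; the E imine is the thermodynamic isomer.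

Step 4
Reactants: 8 oxazolidin-2-one; 9 chloroacetyl chloride
Product: 10 3-(2-chloroacetyl)oxazolidin-2-one
Conditions: NaH (1.0 equiv), THF, 0 °C; then addition to 9, 0 °C → rt
Reagents that add atoms: none
Why: N-acylation of the sodium salt of a cyclic carbamate with an acid chloride; inverse addition keeps the acidic α-chloro imide away from excess base.

Step 5
Reactants: 10 3-(2-chloroacetyl)oxazolidin-2-one
Product: 11 3-(2-azidoacetyl)oxazolidin-2-one
Conditions: NaN3 (1.1 equiv), DMF, rt; water/EtOAc work-up, solvent exchanged to THF without evaporation to dryness
Reagents that add atoms: sodium azide NaN3, [Na+].[N-]=[N+]=[N-]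
Why: SN2 displacement of an α-carbonyl chloride by the weakly basic azide ion, which leaves the imide intact; the small organic azide is handled only in solution, no halogenated solvent is used, and the aqueous washes remove all inorganic azide.

Step 6
Reactants: 11 3-(2-azidoacetyl)oxazolidin-2-one
Product: 13 3-(2-isothiocyanatoacetyl)oxazolidin-2-one, via iminophosphorane 12 (not isolated)
Conditions: PPh3 (1.05 equiv), CS2 (10 equiv), THF, rt
Reagents that add atoms: carbon disulfide, S=C=S
Why: Staudinger reaction of the azide with PPh3 gives the iminophosphorane with loss of N2, and an aza-Wittig reaction with CS2 turns it into the isothiocyanate; this is the standard azide-to-isothiocyanate conversion and is safe only because no azide ion is left to react with CS2.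

Step 7
Reactants: 7 tert-butyl 2,5-dibromo-3-[(E)-{[(2-nitrophenyl)sulfonyl]imino}methyl]-1H-indole-1-carboxylate; 13 3-(2-isothiocyanatoacetyl)oxazolidin-2-one
Product: 15 3-{[(4R,5S)-4-[1-(tert-butoxycarbonyl)-2,5-dibromo-1H-indol-3-yl]-3-[(2-nitrophenyl)sulfonyl]-2-thioxoimidazolidin-5-yl]carbonyl}oxazolidin-2-one, via open-chain Mannich adduct 14 (not isolated)
Conditions: quinine-derived thiourea catalyst (10 mol%), 13 (1.2 equiv), 4 Å MS, toluene/CH2Cl2, −20 °C
Reagents that add atoms: none
Why: The quinuclidine nitrogen of the catalyst removes a proton from the doubly activated CH2 of 13 and keeps the enolate as a hydrogen-bonded ion pair, while the thiourea N–H bonds hold the sulfonyl imine 7 (bifunctional catalysis). Mannich addition of the enolate carbon to the imine carbon forms C4–C5 and gives the sulfonamide anion of 14. That nitrogen then adds to the central carbon of the isothiocyanate and forms N3–C2; the closure is 5-exo-dig when counted on the C=S bond, the charge passing into the N1–C2–S unit, and proton transfer to N1 frees the catalyst. The closest known reaction type is the enantioselective Mannich addition–cyclisation of α-isothiocyanato imides with N-sulfonyl aldimines under cinchona thiourea catalysis. C4 is controlled by the catalyst, which has to deliver the enolate to the Si face of the imine carbon (N > indolyl > H); this is (R) because C5, which bears N1, outranks the indolyl carbon. C5 follows from the relative topicity of the addition and should end up trans to the indolyl group, the less crowded arrangement; its configuration is irrelevant because C5 becomes a methylene in step 9. The step needs 1,2-addition to the C=N bond in preference to displacement of the C2 bromide and a high facial bias: the carbamate and the sulfonyl group make the imine carbon the most electrophilic site, the catalytic weak base keeps the enolate concentration low, and the irreversible ring closure stops any retro-Mannich leakage of the C4 configuration.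

Step 8
Reactants: 15 3-{[(4R,5S)-4-[1-(tert-butoxycarbonyl)-2,5-dibromo-1H-indol-3-yl]-3-[(2-nitrophenyl)sulfonyl]-2-thioxoimidazolidin-5-yl]carbonyl}oxazolidin-2-one
Product: 16 (4R,5S)-4-[1-(tert-butoxycarbonyl)-2,5-dibromo-1H-indol-3-yl]-3-[(2-nitrophenyl)sulfonyl]-2-thioxoimidazolidine-5-carboxylic acid
Conditions: LiOH·H2O (2.2 equiv), THF/H2O (3:1), 0 °C; then 1 M HCl to pH 3, 0 °C
Reagents that add atoms: lithium hydroxide LiOH, [Li+].[OH-]
Why: Imide hydrolysis at the exocyclic carbonyl, which is activated by the α-nitrogen and unhindered because the oxazolidinone has no ring substituent; peroxide is left out because it would oxidise the thiocarbonyl. Ring-opening by β-elimination of N3 from the C5 enolate would be the reverse of a 5-endo-trig closure and is stereoelectronically disfavoured, so C4 should be safe, and epimerisation at C5 is harmless.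

Step 9
Reactants: 16 (4R,5S)-4-[1-(tert-butoxycarbonyl)-2,5-dibromo-1H-indol-3-yl]-3-[(2-nitrophenyl)sulfonyl]-2-thioxoimidazolidine-5-carboxylic acid
Product: 18 tert-butyl 2,5-dibromo-3-{(4R)-3-[(2-nitrophenyl)sulfonyl]-2-thioxoimidazolidin-4-yl}-1H-indole-1-carboxylate, via thiohydroxamate ester 17 (not isolated)
Conditions: N-hydroxypyridine-2-thione, DCC, DMAP (cat.), CH2Cl2, 0 °C → rt, dark; then t-BuSH (10 equiv), visible light (white LED), rt
Reagents that add atoms: none
Why: Barton reductive decarboxylation: carbodiimide esterification gives the thiohydroxamate ester, light cleaves its N–O bond, loss of CO2 gives the N1-stabilised C5 radical, and hydrogen transfer from the thiol completes the chain; a thiol, unlike a stannane, does not reduce aryl bromides. The activated ester cannot acylate the thiocarbonyl sulfur internally, since that would require a bridged bicycle, and C4 is not involved.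

Step 10
Reactants: 18 tert-butyl 2,5-dibromo-3-{(4R)-3-[(2-nitrophenyl)sulfonyl]-2-thioxoimidazolidin-4-yl}-1H-indole-1-carboxylate
Product: 20 (4R)-4-(2,5-dibromo-1H-indol-3-yl)imidazolidine-2-thione, via Boc-protected thiourea 19 (not isolated)
Conditions: 4-mercaptobenzoic acid (2 equiv), K2CO3 (6 equiv), DMF, rt; then MeOH, 55 °C
Reagents that add atoms: none
Why: The thiolate attacks the nitro-substituted ring at the sulfonyl-bearing carbon (nucleophilic aromatic ipso-substitution through a Meisenheimer adduct), releasing SO2 and the thiourea nitrogen of 19; K2CO3 in warm methanol then removes the carbamate from the indole nitrogen by methanolysis. The sulfonyl group leaves first, so N3 is no longer a leaving group when the indole nitrogen becomes free, and no acid touches the 2-bromoindole.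

Step 11
Reactants: 20 (4R)-4-(2,5-dibromo-1H-indol-3-yl)imidazolidine-2-thione
Product: 22 (4R)-4-(2,5-dibromo-1H-indol-3-yl)-4,5-dihydro-1H-imidazol-2-amine, via isothiouronium iodide 21 (not isolated)
Conditions: MeI (1.1 equiv), MeOH, rt; evaporation; 7 M NH3 in MeOH, sealed tube, 65 °C; basic ion-exchange resin
Reagents that add atoms: ammonia, N
Why: S-Methylation of the soft thiocarbonyl sulfur gives the isothiouronium salt, and ammonia replaces methanethiolate by addition–elimination at C2 (guanylation with an S-methylisothiourea); without added base the indole N–H is not alkylated, and C4 takes no part.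

## Compound list

1 | 5-bromooxindole (5-bromo-1,3-dihydro-2H-indol-2-one) | O=C1Cc2cc(Br)ccc2N1 | starting material
2 | 5-bromo-3-[(dimethylamino)methylene]indolin-2-one | CN(C)C=C1C(=O)Nc2ccc(Br)cc12 | intermediate
3 | 2,5-dibromo-3-[(dimethylamino)methylene]-3H-indole | CN(C)C=C1C(Br)=Nc2ccc(Br)cc12 | intermediate
4 | 2,5-dibromo-1H-indole-3-carbaldehyde | O=Cc1c(Br)[nH]c2ccc(Br)cc12 | intermediate
5 | tert-butyl 2,5-dibromo-3-formyl-1H-indole-1-carboxylate | CC(C)(C)OC(=O)n1c(Br)c(C=O)c2cc(Br)ccc21 | intermediate
6 | 2-nitrobenzenesulfonamide | NS(=O)(=O)c1ccccc1[N+](=O)[O-] | starting material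
7 | tert-butyl 2,5-dibromo-3-[(E)-{[(2-nitrophenyl)sulfonyl]imino}methyl]-1H-indole-1-carboxylate | CC(C)(C)OC(=O)n1c(Br)c(/C=N/S(=O)(=O)c2ccccc2[N+](=O)[O-])c2cc(Br)ccc21 | intermediate
8 | oxazolidin-2-one | O=C1NCCO1 | starting material
9 | chloroacetyl chloride | ClCC(Cl)=O | starting material
10 | 3-(2-chloroacetyl)oxazolidin-2-one | ClCC(=O)N1CCOC1=O | intermediate
11 | 3-(2-azidoacetyl)oxazolidin-2-one | [N-]=[N+]=NCC(=O)N1CCOC1=O | intermediate
12 | 3-{2-[(triphenyl-λ5-phosphanylidene)amino]acetyl}oxazolidin-2-one | O=C(CN=P(c1ccccc1)(c1ccccc1)c1ccccc1)N1CCOC1=O | intermediate
13 | 3-(2-isothiocyanatoacetyl)oxazolidin-2-one | S=C=NCC(=O)N1CCOC1=O | intermediate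
14 | 3-{(2S,3R)-3-[1-(tert-butoxycarbonyl)-2,5-dibromo-1H-indol-3-yl]-2-isothiocyanato-3-{[(2-nitrophenyl)sulfonyl]amino}propanoyl}oxazolidin-2-one | O=[N+]([O-])c1ccccc1S(=O)(=O)N[C@H](c1c(Br)n(C(=O)OC(C)(C)C)c2ccc(Br)cc12)[C@H](N=C=S)C(=O)N1CCOC1=O | intermediate
15 | 3-{[(4R,5S)-4-[1-(tert-butoxycarbonyl)-2,5-dibromo-1H-indol-3-yl]-3-[(2-nitrophenyl)sulfonyl]-2-thioxoimidazolidin-5-yl]carbonyl}oxazolidin-2-one (trans) | O=[N+]([O-])c1ccccc1S(=O)(=O)N1[C@H](c2c(Br)n(C(=O)OC(C)(C)C)c3ccc(Br)cc23)[C@@H](C(=O)N2CCOC2=O)NC1=S | intermediate
16 | (4R,5S)-4-[1-(tert-butoxycarbonyl)-2,5-dibromo-1H-indol-3-yl]-3-[(2-nitrophenyl)sulfonyl]-2-thioxoimidazolidine-5-carboxylic acid | O=[N+]([O-])c1ccccc1S(=O)(=O)N1[C@H](c2c(Br)n(C(=O)OC(C)(C)C)c3ccc(Br)cc23)[C@@H](C(=O)O)NC1=S | intermediate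
17 | 2-thioxopyridin-1(2H)-yl ester of 16 | O=[N+]([O-])c1ccccc1S(=O)(=O)N1[C@H](c2c(Br)n(C(=O)OC(C)(C)C)c3ccc(Br)cc23)[C@@H](C(=O)On2ccccc2=S)NC1=S | intermediate
18 | tert-butyl 2,5-dibromo-3-{(4R)-3-[(2-nitrophenyl)sulfonyl]-2-thioxoimidazolidin-4-yl}-1H-indole-1-carboxylate | O=[N+]([O-])c1ccccc1S(=O)(=O)N1[C@H](c2c(Br)n(C(=O)OC(C)(C)C)c3ccc(Br)cc23)CNC1=S | intermediate
19 | tert-butyl 2,5-dibromo-3-[(4R)-2-thioxoimidazolidin-4-yl]-1H-indole-1-carboxylate | S=C1N[C@H](c2c(Br)n(C(=O)OC(C)(C)C)c3ccc(Br)cc23)CN1 | intermediate
20 | (4R)-4-(2,5-dibromo-1H-indol-3-yl)imidazolidine-2-thione | S=C1N[C@H](c2c(Br)[nH]c3ccc(Br)cc23)CN1 | intermediate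
21 | (4R)-4-(2,5-dibromo-1H-indol-3-yl)-2-(methylsulfanyl)-4,5-dihydro-1H-imidazol-3-ium iodide | CSC1=[NH+][C@H](c2c(Br)[nH]c3ccc(Br)cc23)CN1.[I-] | intermediate
22 | (4R)-4-(2,5-dibromo-1H-indol-3-yl)-4,5-dihydro-1H-imidazol-2-amine | NC1=N[C@H](c2c(Br)[nH]c3ccc(Br)cc23)CN1 | target

## Step count and least certain steps

Total step count: 11. Longest linear sequence: 8 steps (steps 1, 2, 3, 7, 8, 9, 10, 11; the branch through steps 4, 5, 6 is equally long).

**Key step (step 7).** The likeliest failure is insufficient or reversed facial selectivity, because an imine flanked by the C2 bromine and the benzo ring fits the catalyst less well than a simple aryl imine. An uncatalysed background addition and displacement of the activated C2 bromide by the enolate or the amine catalyst are further risks. A reversed sense alone is met by the pseudoenantiomeric catalyst. The fallback proper replaces catalyst control by auxiliary control: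
- It sets out from 5, which would be condensed with tert-butanesulfinamide and Ti(OEt)4 to the N-sulfinyl imine F1. The auxiliary enantiomer chosen is whichever directs the chelate-controlled enolate addition to the Si face.
- Soft enolisation of 13 (MgBr2·OEt2, iPr2NEt, CH2Cl2, −40 °C) and addition through a chelated transition state, followed by the same ring closure, would give the N3-sulfinyl thioxoimidazolidine imide F2.
- HCl in methanol at 0 °C would remove the sulfinyl group to give the N3-unsubstituted imide F3, and LiOH as in step 8 would give the acid F4.
- Thiohydroxamate ester decarboxylation of F4 as in step 9 comes back to the route at 19, which is then taken through the methanolysis half of step 10 to 20.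

**Step 3.** Condensation of a hindered, electron-poor aldehyde with a weakly nucleophilic sulfonamide may stall, and ethoxide transfer from titanium may displace the C2 bromide or cleave the carbamate. The fallback is an imino-group transfer with no alkoxide or water present. From 6, SOCl2 at reflux would give N-sulfinyl-2-nitrobenzenesulfonamide F5. Heating F5 with 5 in toluene (cycloaddition to the carbonyl and loss of SO2) comes back to the route at 7.

**Step 8.** Hydroxide may attack the ring carbonyl of the oxazolidinone and open it to a hydroxyethyl amide instead of cleaving the exocyclic acyl bond. The fallback separates acyl transfer from hydrolysis. From 15, MeOMgBr (from MeMgBr and MeOH, 0 °C) would exchange only the exocyclic acyl group and give the methyl ester F6. LiOH at 0 °C, now without a competing ring carbonyl, comes back to the route at 16.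

**Step 9.** The C5 radical may be intercepted before hydrogen transfer, by ipso attack on the electron-poor nitroaryl ring or addition to the nitro group, and the light-sensitive ester may form inefficiently beside the sulfonyl thiourea. The fallback reverses the order of deprotection and decarboxylation so that no nitroarene is present in the radical step. From 16, the conditions of step 10 would give the fully deprotected thiourea acid F7. Esterification of F7 with N-hydroxypyridine-2-thione and photolysis with t-BuSH comes back to the route at 20.

**Step 10.** Methanolysis of the carbamate may be incomplete, or C4 may erode through reversible ionisation of the C4–N3 bond once the indole nitrogen is free in hot basic methanol. The fallback keeps the carbamate to the end and removes it with acid instead of base. From 18, the thiolate cleavage alone (MeCN, rt) gives 19, which is isolated. MeI would give the Boc-protected isothiouronium iodide F8, and ammonia in methanol at the lowest workable temperature the Boc-protected guanidine F9. Any carbamate lost at this stage gives 22 directly. Brief treatment of F9 with TFA in CH2Cl2 at 0 °C and neutralisation comes back to the route at 22.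

## Further compounds

F1 | step 7 | tert-butyl 2,5-dibromo-3-{(E)-[(tert-butylsulfinyl)imino]methyl}-1H-indole-1-carboxylate (one enantiomer; the SMILES of F1 and F2 omit the configuration at the sulfinyl sulfur) | CC(C)(C)S(=O)/N=C/c1c(Br)n(C(=O)OC(C)(C)C)c2ccc(Br)cc12
F2 | step 7 | 3-{[(4R,5S)-4-[1-(tert-butoxycarbonyl)-2,5-dibromo-1H-indol-3-yl]-3-(tert-butylsulfinyl)-2-thioxoimidazolidin-5-yl]carbonyl}oxazolidin-2-one | CC(C)(C)S(=O)N1[C@H](c2c(Br)n(C(=O)OC(C)(C)C)c3ccc(Br)cc23)[C@@H](C(=O)N2CCOC2=O)NC1=S
F3 | step 7 | 3-{[(4R,5S)-4-[1-(tert-butoxycarbonyl)-2,5-dibromo-1H-indol-3-yl]-2-thioxoimidazolidin-5-yl]carbonyl}oxazolidin-2-one | N1[C@H](c2c(Br)n(C(=O)OC(C)(C)C)c3ccc(Br)cc23)[C@@H](C(=O)N2CCOC2=O)NC1=S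
F4 | step 7 | (4R,5S)-4-[1-(tert-butoxycarbonyl)-2,5-dibromo-1H-indol-3-yl]-2-thioxoimidazolidine-5-carboxylic acid | N1[C@H](c2c(Br)n(C(=O)OC(C)(C)C)c3ccc(Br)cc23)[C@@H](C(=O)O)NC1=S
F5 | step 3 | N-sulfinyl-2-nitrobenzenesulfonamide | O=S=NS(=O)(=O)c1ccccc1[N+](=O)[O-]
F6 | step 8 | methyl (4R,5S)-4-[1-(tert-butoxycarbonyl)-2,5-dibromo-1H-indol-3-yl]-3-[(2-nitrophenyl)sulfonyl]-2-thioxoimidazolidine-5-carboxylate | O=[N+]([O-])c1ccccc1S(=O)(=O)N1[C@H](c2c(Br)n(C(=O)OC(C)(C)C)c3ccc(Br)cc23)[C@@H](C(=O)OC)NC1=S
F7 | step 9 | (4R,5S)-4-(2,5-dibromo-1H-indol-3-yl)-2-thioxoimidazolidine-5-carboxylic acid | N1[C@H](c2c(Br)[nH]c3ccc(Br)cc23)[C@@H](C(=O)O)NC1=S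
F8 | step 10 | (4R)-4-[1-(tert-butoxycarbonyl)-2,5-dibromo-1H-indol-3-yl]-2-(methylsulfanyl)-4,5-dihydro-1H-imidazol-3-ium iodide | CSC1=[NH+][C@H](c2c(Br)n(C(=O)OC(C)(C)C)c3ccc(Br)cc23)CN1.[I-]
F9 | step 10 | tert-butyl 3-[(4R)-2-amino-4,5-dihydro-1H-imidazol-4-yl]-2,5-dibromo-1H-indole-1-carboxylate | NC1=N[C@H](c2c(Br)n(C(=O)OC(C)(C)C)c3ccc(Br)cc23)CN1
A1 | alternative 1 | N-(4-bromo-2-iodophenyl)-N-(4-methoxybenzyl)-2-[(4R)-1,3-bis(4-methoxybenzyl)-2-oxoimidazolidin-4-yl]acetamide | COc1ccc(CN(C(=O)C[C@@H]2CN(Cc3ccc(OC)cc3)C(=O)N2Cc2ccc(OC)cc2)c2ccc(Br)cc2I)cc1
A2 | alternative 1 | 5-bromo-1-(4-methoxybenzyl)-3-[(4R)-1,3-bis(4-methoxybenzyl)-2-oxoimidazolidin-4-yl]indolin-2-one | COc1ccc(CN2C(=O)C([C@@H]3CN(Cc4ccc(OC)cc4)C(=O)N3Cc3ccc(OC)cc3)c3cc(Br)ccc32)cc1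
A3 | alternative 2 | 1-[(1S)-1-(2,5-dibromo-1-tosyl-1H-indol-3-yl)ethyl]-3-[(2,2,2-trichloroethoxy)sulfonyl]guanidine | C[C@H](NC(N)=NS(=O)(=O)OCC(Cl)(Cl)Cl)c1c(Br)n(S(=O)(=O)c2ccc(C)cc2)c2ccc(Br)cc12
A4 | alternative 2 | 2,2,2-trichloroethyl N-[(4R)-4-(2,5-dibromo-1-tosyl-1H-indol-3-yl)imidazolidin-2-ylidene]sulfamate | ClC(Cl)(Cl)COS(=O)(=O)N=C1N[C@H](c2c(Br)n(S(=O)(=O)c3ccc(C)cc3)c3ccc(Br)cc23)CN1
A5 | alternative 3 | (3S)-3-(5-bromo-1-tosyl-1H-indol-3-yl)-3-[(tert-butoxycarbonyl)amino]propanoic acid | CC(C)(C)OC(=O)N[C@H](c1cn(S(=O)(=O)c2ccc(C)cc2)c2ccc(Br)cc12)CC(=O)O
A6 | alternative 3 | tert-butyl (5R)-5-(5-bromo-1-tosyl-1H-indol-3-yl)-2-oxoimidazolidine-1-carboxylate (N3-Boc, C4 (R) with target locants) | CC(C)(C)OC(=O)N1[C@H](c2cn(S(=O)(=O)c3ccc(C)cc3)c3ccc(Br)cc23)CNC1=O
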